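Everything rests on opening the γ-lactone (ring D: O, C16–C19) at C18–C19 and O–C19. The feature used is the 1,4-relationship in ring D between the fully substituted, oxygen-bearing C16 and the acyl carbon C19: C17 and C18 are carried as a vinyl group on C16, and C19 is supplied by carbon monoxide. In one operation, rhodium-catalysed hydroformylation makes the linear aldehyde and the C16 hydroxyl closes it to the lactol, which is then oxidised. The precursor is the 2,5-trans oxolane (C12–C15) bearing the complete (E,E)-diene chain, ended by a primary chloride, and the C16 methyl vinyl carbinol; C12 comes from (R)-linalool, C15 and C16 from one Sharpless epoxidation–cyclisation.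

Key step: step 12

Remarks on the chemistry
- Numbering: C5–C11 is the chain from the butenolide to the oxolane (methyl on C8, alkenes C7=C8 and C10=C11); C12–C15 are the oxolane carbons (methyl on C12); C16–C19 are the carbons of lactone ring D (methyl on C16, C19 the carbonyl).
- Design: the chain terminus C5 is carried as a primary chloride, which is inert through steps 6–13 and is exchanged for iodide in step 14, so the chain needs no hydroxyl protecting group.
- Assumption: (R)-(−)-linalool of high enantiomeric purity and 5-chloro-2-methylpent-2-ene are taken as catalogue compounds; any (S)-linalool would end as the C12-epimeric oxolane in step 2 and be removed there by chromatography.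

Step 1
Reactants: 1 (R)-(−)-linalool, (3R)-3,7-dimethylocta-1,6-dien-3-ol
Product: 2 (2E,6R)-2,6-dimethylocta-2,7-diene-1,6-diol
Conditions: SeO2 (0.3 equiv), t-BuOOH (3 equiv), salicylic acid (0.1 equiv), CH2Cl2, rt
Reagents that add atoms: tert-butyl hydroperoxide, CC(C)(C)OO
Why: the Riley-type allylic oxidation (ene reaction, then [2,3]-sigmatropic shift) hydroxylates the methyl group trans to the chain on the trisubstituted alkene and so gives the (E)-allylic alcohol, while the vinyl group has no allylic hydrogen and the stereocentre of 1 (the future C12) is not touched.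

Step 2
Reactants: 2 (2E,6R)-2,6-dimethylocta-2,7-diene-1,6-diol
Product: 4 (2S)-2-[(2R,5R)-5-ethenyl-5-methyloxolan-2-yl]propane-1,2-diol, via epoxy alcohol 3 (not isolated)
Conditions: Ti(Oi-Pr)4 (10 mol %), L-(+)-diethyl tartrate (12 mol %), t-BuOOH, 4 Å molecular sieves, CH2Cl2, −20 °C; then CSA (10 mol %), 0 °C → rt
Reagents that add atoms: tert-butyl hydroperoxide, CC(C)(C)OO
Why: Katsuki–Sharpless asymmetric epoxidation with the L-(+)-tartrate oxidises only the primary trisubstituted allylic alcohol and sets the (2S,3S)-epoxide (future C16 and C15) under reagent control, and acid then lets the C12 tertiary hydroxyl open the epoxide at C15 by 5-exo-tet SN2 attack with inversion, so that C15 becomes R, C16 stays S and the oxolane is 2,5-trans; attack at C16 is disfavoured by the electron-withdrawing CH2OH group next to it.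

Step 3
Reactants: 4 (2S)-2-[(2R,5R)-5-ethenyl-5-methyloxolan-2-yl]propane-1,2-diol
Product: 5 (4S)-4-[(2R,5R)-5-ethenyl-5-methyloxolan-2-yl]-2,2,4-trimethyl-1,3-dioxolane
Conditions: 2,2-dimethoxypropane, PPTS (cat.), acetone, rt
Reagents that add atoms: 2,2-dimethoxypropane, COC(C)(C)OC
Why: acid-catalysed transketalisation (acetonide formation) masks both hydroxyls so that neither consumes hydride in step 8, and no stereocentre is involved.

Step 4
Reactants: 5 (4S)-4-[(2R,5R)-5-ethenyl-5-methyloxolan-2-yl]-2,2,4-trimethyl-1,3-dioxolane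
Product: 7 (2R,5R)-2-methyl-5-[(4S)-2,2,4-trimethyl-1,3-dioxolan-4-yl]oxolane-2-carbaldehyde, via ozonide 6 (not isolated)
Conditions: O3, CH2Cl2, −78 °C; then PPh3, −78 °C → rt
Reagents that add atoms: ozone, [O-][O+]=O
Why: ozonolysis with reductive work-up cleaves the only alkene present to the aldehyde, which cannot epimerise because C12 is fully substituted.

Step 5
Reactants: 7 (2R,5R)-2-methyl-5-[(4S)-2,2,4-trimethyl-1,3-dioxolan-4-yl]oxolane-2-carbaldehyde
Product: 8 (4S)-4-[(2R,5R)-5-ethynyl-5-methyloxolan-2-yl]-2,2,4-trimethyl-1,3-dioxolane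
Conditions: dimethyl (1-diazo-2-oxopropyl)phosphonate, K2CO3, MeOH, 0 °C → rt
Reagents that add atoms: dimethyl (1-diazo-2-oxopropyl)phosphonate, CC(=O)C(=[N+]=[N-])P(=O)(OC)OC
Why: the Ohira–Bestmann variant of the Seyferth–Gilbert homologation converts the non-enolisable aldehyde into the terminal alkyne under mild basic conditions that leave the acetonide intact.

Step 6
Reactants: 9 5-chloro-2-methylpent-2-ene
Product: 10 (2E)-5-chloro-2-methylpent-2-en-1-ol
Conditions: SeO2 (0.3 equiv), t-BuOOH (3 equiv), salicylic acid (0.1 equiv), CH2Cl2, rt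
Reagents that add atoms: tert-butyl hydroperoxide, CC(C)(C)OO
Why: the same Riley-type allylic oxidation of the gem-dimethyl alkene should give the (E)-allylic alcohol, which fixes the C7=C8 geometry of the target, and the primary chloride is inert.

Step 7
Reactants: 10 (2E)-5-chloro-2-methylpent-2-en-1-ol
Product: 11 (2E)-1-bromo-5-chloro-2-methylpent-2-ene
Conditions: PBr3 (0.4 equiv), Et2O, 0 °C
Reagents that add atoms: phosphorus tribromide, BrP(Br)Br
Why: PBr3 converts the primary allylic alcohol into the bromide by SN2 displacement without allylic transposition or loss of the (E) geometry.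

Step 8
Reactants: 8 (4S)-4-[(2R,5R)-5-ethynyl-5-methyloxolan-2-yl]-2,2,4-trimethyl-1,3-dioxolane; 11 (2E)-1-bromo-5-chloro-2-methylpent-2-ene
Product: 13 (4S)-4-[(2R,5R)-5-[(1E,4E)-7-chloro-4-methylhepta-1,4-dien-1-yl]-5-methyloxolan-2-yl]-2,2,4-trimethyl-1,3-dioxolane, via alkenylzirconocene chloride 12 (not isolated)
Conditions: Cp2Zr(H)Cl (1.3 equiv), THF, rt; then 11, Pd(PPh3)4 (5 mol %), 0 °C → rt
Reagents that add atoms: none
Why: syn hydrozirconation of the terminal alkyne places zirconium on C10 and gives the (E)-alkenylzirconocene, and the Negishi alkenyl–allyl coupling through a π-allylpalladium intermediate joins C10 to the unsubstituted allyl terminus C9 with retention of both alkene geometries, the primary chloride being inert to zerovalent palladium under these conditions.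

Step 9
Reactants: 13 (4S)-4-[(2R,5R)-5-[(1E,4E)-7-chloro-4-methylhepta-1,4-dien-1-yl]-5-methyloxolan-2-yl]-2,2,4-trimethyl-1,3-dioxolane
Product: 14 (2S)-2-[(2R,5R)-5-[(1E,4E)-7-chloro-4-methylhepta-1,4-dien-1-yl]-5-methyloxolan-2-yl]propane-1,2-diol
Conditions: AcOH/THF/H2O (3:1:1), 45 °C
Reagents that add atoms: none
Why: mild aqueous acid hydrolysis removes the acetonide while the chloride, the skipped diene and the allylic ether at C12 should survive.

Step 10
Reactants: 14 (2S)-2-[(2R,5R)-5-[(1E,4E)-7-chloro-4-methylhepta-1,4-dien-1-yl]-5-methyloxolan-2-yl]propane-1,2-diol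
Product: 15 (2R)-2-[(2R,5R)-5-[(1E,4E)-7-chloro-4-methylhepta-1,4-dien-1-yl]-5-methyloxolan-2-yl]-2-hydroxypropanal
Conditions: 2-iodoxybenzoic acid (IBX, 1.5 equiv), DMSO, rt
Reagents that add atoms: none
Why: IBX oxidises the primary alcohol of a 1,2-diol to the aldehyde without glycol cleavage, the tertiary hydroxyl cannot be oxidised and the fully substituted C16 cannot epimerise (its descriptor becomes R only because CHO now outranks C15).

Step 11
Reactants: 15 (2R)-2-[(2R,5R)-5-[(1E,4E)-7-chloro-4-methylhepta-1,4-dien-1-yl]-5-methyloxolan-2-yl]-2-hydroxypropanal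
Product: 16 (2S)-2-[(2R,5R)-5-[(1E,4E)-7-chloro-4-methylhepta-1,4-dien-1-yl]-5-methyloxolan-2-yl]but-3-en-2-ol
Conditions: Ph3PCH3Br (3 equiv), KOt-Bu (2.8 equiv), THF, 0 °C; then 15, 0 °C
Reagents that add atoms: methyltriphenylphosphonium bromide, C[P+](c1ccccc1)(c1ccccc1)c1ccccc1.[Br-]
Why: Wittig methylenation with excess ylide (one equivalent is taken up by the free hydroxyl) turns the aldehyde into the vinyl group, and the primary chloride is too poor an electrophile to alkylate the ylide at 0 °C.

Step 12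
Reactants: 16 (2S)-2-[(2R,5R)-5-[(1E,4E)-7-chloro-4-methylhepta-1,4-dien-1-yl]-5-methyloxolan-2-yl]but-3-en-2-ol
Product: 18 (5S)-5-[(2R,5R)-5-[(1E,4E)-7-chloro-4-methylhepta-1,4-dien-1-yl]-5-methyloxolan-2-yl]-5-methyloxolan-2-ol (both anomers), via hydroxy aldehyde 17 (not isolated)
Conditions: Rh(acac)(CO)2 (1 mol %), PPh3 (10 mol %), CO/H2 (1:1, 20 bar), toluene, 60 °C
Reagents that add atoms: carbon monoxide, [C-]#[O+]
Why: A rhodium hydride of the HRh(CO)(PPh3)2 type adds across the monosubstituted C17=C18 bond with rhodium on the terminal carbon C18, CO inserts and hydrogenolysis of the acyl releases the linear aldehyde 17 (new C18–C19 bond), whose carbonyl is then attacked by the C16 hydroxyl to give the lactol (new O–C19 bond). The closest known reaction is the hydroformylation of linalool-type tertiary vinyl carbinols, which gives 2-hydroxyoxolanes directly. Ring D closes by 5-exo-trig addition of the hydroxyl oxygen to the aldehyde carbon. The only new stereocentre is the hemiacetal carbon C19, which is left uncontrolled because step 13 removes it, while C12, C15 and C16 are not touched. The step needs chemoselectivity for the vinyl group over the C10=C11 and C7=C8 alkenes and linear regioselectivity: the first should follow from the much higher rate of monosubstituted alkenes with the moderately active PPh3-modified catalyst at 60 °C, the second from the fully substituted C16, which keeps rhodium off the internal carbon C17. The primary chloride and the allylic ether at C12 are inert to these neutral conditions.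

Step 13
Reactants: 18 (5S)-5-[(2R,5R)-5-[(1E,4E)-7-chloro-4-methylhepta-1,4-dien-1-yl]-5-methyloxolan-2-yl]-5-methyloxolan-2-ol
Product: 19 (5S)-5-[(2R,5R)-5-[(1E,4E)-7-chloro-4-methylhepta-1,4-dien-1-yl]-5-methyloxolan-2-yl]-5-methyloxolan-2-one
Conditions: TEMPO (10 mol %), PhI(OAc)2 (1.3 equiv), CH2Cl2, rt
Reagents that add atoms: none
Why: oxoammonium (TEMPO) oxidation of the hemiacetal C19–H converts both anomers into the one γ-lactone and should not touch the alkenes.

Step 14
Reactants: 19 (5S)-5-[(2R,5R)-5-[(1E,4E)-7-chloro-4-methylhepta-1,4-dien-1-yl]-5-methyloxolan-2-yl]-5-methyloxolan-2-one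
Product: 20 (5S)-5-[(2R,5R)-5-[(1E,4E)-7-iodo-4-methylhepta-1,4-dien-1-yl]-5-methyloxolan-2-yl]-5-methyloxolan-2-one
Conditions: NaI (5 equiv), acetone, reflux
Reagents that add atoms: sodium iodide, [Na+].[I-]
Why: Finkelstein exchange, driven by precipitation of NaCl, gives the primary iodide needed for a clean enolate alkylation.

Step 15
Reactants: 21 3-bromooxolan-2-one (α-bromo-γ-butyrolactone)
Product: 22 3-(phenylsulfanyl)oxolan-2-one (racemic)
Conditions: PhSH, Et3N, CH2Cl2, 0 °C → rt
Reagents that add atoms: benzenethiol, Sc1ccccc1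
Why: SN2 displacement of the activated α-bromide by thiolate gives the sulfenyl lactone, used as the racemate because this centre is destroyed in step 17.

Step 16
Reactants: 20 (5S)-5-[(2R,5R)-5-[(1E,4E)-7-iodo-4-methylhepta-1,4-dien-1-yl]-5-methyloxolan-2-yl]-5-methyloxolan-2-one; 22 3-(phenylsulfanyl)oxolan-2-one
Product: 24 3-[(3E,6E)-4-methyl-7-[(2R,5R)-2-methyl-5-[(2S)-2-methyl-5-oxooxolan-2-yl]oxolan-2-yl]hepta-3,6-dien-1-yl]-3-(phenylsulfanyl)oxolan-2-one (both epimers at the sulfur-bearing carbon), via lithium enolate 23 (not isolated)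
Conditions: 22 (1.5 equiv), LiHMDS (1.45 equiv), THF, −78 °C; then DMPU, 20, −78 °C → rt
Reagents that add atoms: none
Why: the sulfur-stabilised lactone enolate is a soft, weakly basic nucleophile that alkylates primary iodides by SN2 (the standard way of attaching α-substituted butenolides), and forming it with slightly less than one equivalent of base leaves none to enolise the ring D lactone.

Step 17
Reactants: 24 3-[(3E,6E)-4-methyl-7-[(2R,5R)-2-methyl-5-[(2S)-2-methyl-5-oxooxolan-2-yl]oxolan-2-yl]hepta-3,6-dien-1-yl]-3-(phenylsulfanyl)oxolan-2-one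
Product: 26 3-[(3E,6E)-4-methyl-7-[(2R,5R)-2-methyl-5-[(2S)-2-methyl-5-oxooxolan-2-yl]oxolan-2-yl]hepta-3,6-dien-1-yl]furan-2(5H)-one (CNP0301418.1), via sulfoxide 25 (not isolated)
Conditions: mCPBA (1.0 equiv), CH2Cl2, −78 °C; then toluene, 110 °C
Reagents that add atoms: none
Why: at −78 °C the sulfide is oxidised to the sulfoxide far faster than the alkenes are epoxidised, and thermal syn elimination of benzenesulfenic acid toward the ring CH2 should give the conjugated endocyclic butenolide and remove the sulfur-bearing stereocentre.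

Compound list
1 | (R)-(−)-linalool, (3R)-3,7-dimethylocta-1,6-dien-3-ol | C=C[C@](C)(O)CCC=C(C)C | starting material
2 | (2E,6R)-2,6-dimethylocta-2,7-diene-1,6-diol | C=C[C@](C)(O)CC/C=C(\C)CO | intermediate
3 | epoxy alcohol, (3R)-5-[(2S,3S)-3-(hydroxymethyl)-3-methyloxiran-2-yl]-3-methylpent-1-en-3-ol | C=C[C@](C)(O)CC[C@@H]1O[C@@]1(C)CO | intermediate (not isolated)
4 | (2S)-2-[(2R,5R)-5-ethenyl-5-methyloxolan-2-yl]propane-1,2-diol | C=C[C@@]1(C)CC[C@H]([C@@](C)(O)CO)O1 | intermediate
5 | (4S)-4-[(2R,5R)-5-ethenyl-5-methyloxolan-2-yl]-2,2,4-trimethyl-1,3-dioxolane | C=C[C@@]1(C)CC[C@H]([C@]2(C)COC(C)(C)O2)O1 | intermediate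
6 | ozonide, 3-[(2R,5R)-2-methyl-5-[(4S)-2,2,4-trimethyl-1,3-dioxolan-4-yl]oxolan-2-yl]-1,2,4-trioxolane | C1OOC(O1)[C@@]1(C)CC[C@H]([C@]2(C)COC(C)(C)O2)O1 | intermediate (not isolated)
7 | (2R,5R)-2-methyl-5-[(4S)-2,2,4-trimethyl-1,3-dioxolan-4-yl]oxolane-2-carbaldehyde | O=C[C@@]1(C)CC[C@H]([C@]2(C)COC(C)(C)O2)O1 | intermediate
8 | (4S)-4-[(2R,5R)-5-ethynyl-5-methyloxolan-2-yl]-2,2,4-trimethyl-1,3-dioxolane | C#C[C@@]1(C)CC[C@H]([C@]2(C)COC(C)(C)O2)O1 | intermediate
9 | 5-chloro-2-methylpent-2-ene | CC(C)=CCCCl | starting material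
10 | (2E)-5-chloro-2-methylpent-2-en-1-ol | C/C(=C\CCCl)CO | intermediate
11 | (2E)-1-bromo-5-chloro-2-methylpent-2-ene | C/C(=C\CCCl)CBr | intermediate
12 | alkenylzirconocene chloride, chlorobis(cyclopentadienyl)[(E)-2-[(2R,5R)-2-methyl-5-[(4S)-2,2,4-trimethyl-1,3-dioxolan-4-yl]oxolan-2-yl]ethenyl]zirconium | Cl[Zr](/C=C/[C@@]1(C)CC[C@H]([C@]2(C)COC(C)(C)O2)O1)(C1C=CC=C1)C1C=CC=C1 | intermediate (not isolated)
13 | (4S)-4-[(2R,5R)-5-[(1E,4E)-7-chloro-4-methylhepta-1,4-dien-1-yl]-5-methyloxolan-2-yl]-2,2,4-trimethyl-1,3-dioxolane | C/C(=C\CCCl)C/C=C/[C@@]1(C)CC[C@H]([C@]2(C)COC(C)(C)O2)O1 | intermediate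
14 | (2S)-2-[(2R,5R)-5-[(1E,4E)-7-chloro-4-methylhepta-1,4-dien-1-yl]-5-methyloxolan-2-yl]propane-1,2-diol | C/C(=C\CCCl)C/C=C/[C@@]1(C)CC[C@H]([C@@](C)(O)CO)O1 | intermediate
15 | (2R)-2-[(2R,5R)-5-[(1E,4E)-7-chloro-4-methylhepta-1,4-dien-1-yl]-5-methyloxolan-2-yl]-2-hydroxypropanal | C/C(=C\CCCl)C/C=C/[C@@]1(C)CC[C@H]([C@@](C)(O)C=O)O1 | intermediate
16 | (2S)-2-[(2R,5R)-5-[(1E,4E)-7-chloro-4-methylhepta-1,4-dien-1-yl]-5-methyloxolan-2-yl]but-3-en-2-ol (key-step precursor) | C/C(=C\CCCl)C/C=C/[C@@]1(C)CC[C@H]([C@@](C)(O)C=C)O1 | intermediate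
17 | hydroxy aldehyde, (4S)-4-[(2R,5R)-5-[(1E,4E)-7-chloro-4-methylhepta-1,4-dien-1-yl]-5-methyloxolan-2-yl]-4-hydroxypentanal | C/C(=C\CCCl)C/C=C/[C@@]1(C)CC[C@H]([C@@](C)(O)CCC=O)O1 | intermediate (not isolated)
18 | (5S)-5-[(2R,5R)-5-[(1E,4E)-7-chloro-4-methylhepta-1,4-dien-1-yl]-5-methyloxolan-2-yl]-5-methyloxolan-2-ol, both anomers (key-step product) | C/C(=C\CCCl)C/C=C/[C@@]1(C)CC[C@H]([C@]2(C)CCC(O)O2)O1 | intermediate
19 | (5S)-5-[(2R,5R)-5-[(1E,4E)-7-chloro-4-methylhepta-1,4-dien-1-yl]-5-methyloxolan-2-yl]-5-methyloxolan-2-one | C/C(=C\CCCl)C/C=C/[C@@]1(C)CC[C@H]([C@]2(C)CCC(=O)O2)O1 | intermediate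
20 | (5S)-5-[(2R,5R)-5-[(1E,4E)-7-iodo-4-methylhepta-1,4-dien-1-yl]-5-methyloxolan-2-yl]-5-methyloxolan-2-one | C/C(=C\CCI)C/C=C/[C@@]1(C)CC[C@H]([C@]2(C)CCC(=O)O2)O1 | intermediate
21 | 3-bromooxolan-2-one | O=C1OCCC1Br | starting material
22 | 3-(phenylsulfanyl)oxolan-2-one (racemic) | O=C1OCCC1Sc1ccccc1 | intermediate
23 | lithium enolate, lithium 3-(phenylsulfanyl)-4,5-dihydrofuran-2-olate | [Li+].[O-]C1=C(Sc2ccccc2)CCO1 | intermediate (not isolated)
24 | 3-[(3E,6E)-4-methyl-7-[(2R,5R)-2-methyl-5-[(2S)-2-methyl-5-oxooxolan-2-yl]oxolan-2-yl]hepta-3,6-dien-1-yl]-3-(phenylsulfanyl)oxolan-2-one, both epimers at the sulfur-bearing carbon | C/C(=C\CCC1(Sc2ccccc2)CCOC1=O)C/C=C/[C@@]1(C)CC[C@H]([C@]2(C)CCC(=O)O2)O1 | intermediate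
25 | sulfoxide, 3-(benzenesulfinyl)-3-[(3E,6E)-4-methyl-7-[(2R,5R)-2-methyl-5-[(2S)-2-methyl-5-oxooxolan-2-yl]oxolan-2-yl]hepta-3,6-dien-1-yl]oxolan-2-one | C/C(=C\CCC1(S(=O)c2ccccc2)CCOC1=O)C/C=C/[C@@]1(C)CC[C@H]([C@]2(C)CCC(=O)O2)O1 | intermediate (not isolated)
26 | 3-[(3E,6E)-4-methyl-7-[(2R,5R)-2-methyl-5-[(2S)-2-methyl-5-oxooxolan-2-yl]oxolan-2-yl]hepta-3,6-dien-1-yl]furan-2(5H)-one, CNP0301418.1 | C/C(=C\CCC1=CCOC1=O)C/C=C/[C@@]1(C)CC[C@H]([C@]2(C)CCC(=O)O2)O1 | target

Total step count: 17 (steps 6, 7 and 15 prepare the two side fragments).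
Longest linear sequence: 14 steps from 1 (steps 1–5, 8–14, 16 and 17).

Steps most likely to fail

Step 12. What may go wrong: slow turnover at the hindered vinyl group, so that forcing conditions bring hydroformylation or migration of the C10=C11 alkene, or simple hydrogenation of the vinyl group. Fallback: ring D is built by a two-carbon Wittig extension instead of carbonylation. It sets out from aldehyde 15 and replaces steps 11–13. Methyl (triphenylphosphoranylidene)acetate in toluene should give the (E)-γ-hydroxy enoate F1. Conjugate reduction of the enoate alone with [(Ph3P)CuH]6 in wet THF should give the saturated hydroxy ester F2. F2 should close with loss of methanol (PPTS, toluene, 60 °C) to lactone 19, where the route is rejoined.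

Step 8. What may go wrong: loss of the C7=C8 geometry or bond formation at the substituted allyl terminus C7 through syn–anti isomerisation of the π-allylpalladium intermediate, or incomplete hydrozirconation. Fallback: the C10=C11 alkene is made by a Julia–Lythgoe olefination, which involves no allyl–metal species. It sets out from bromide 11 and aldehyde 7 and replaces steps 5 and 8. Lithiated methyl phenyl sulfone (n-BuLi, THF, −78 °C, used in excess) should alkylate 11 to the homoallylic phenyl sulfone F3. The lithio derivative of F3 should add to 7, and trapping of the alkoxide with Ac2O should give the acetoxy sulfone F4 as a diastereomer mixture. Reductive elimination with Na(Hg) and Na2HPO4 in MeOH at −20 °C should then give the (E)-alkene 13, where the route is rejoined.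

Step 16. What may go wrong: E2 loss of HI from the homoallylic iodide to a conjugated diene, or attack of the enolate on the ring D lactone. Fallback: the butenolide is attached by C(sp3)–C(sp2) cross-coupling, with no enolate present. It sets out from iodide 20 and replaces steps 15–17. Zinc insertion (Zn dust, LiCl, THF) should give the alkylzinc iodide F5. Negishi coupling of F5 with commercial 3-bromofuran-2(5H)-one (Pd(dppf)Cl2, THF, rt) should give target 26 directly.

Further compounds
F1 | step 12 | methyl (2E,4S)-4-[(2R,5R)-5-[(1E,4E)-7-chloro-4-methylhepta-1,4-dien-1-yl]-5-methyloxolan-2-yl]-4-hydroxypent-2-enoate | C/C(=C\CCCl)C/C=C/[C@@]1(C)CC[C@H]([C@@](C)(O)/C=C/C(=O)OC)O1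
F2 | step 12 | methyl (4S)-4-[(2R,5R)-5-[(1E,4E)-7-chloro-4-methylhepta-1,4-dien-1-yl]-5-methyloxolan-2-yl]-4-hydroxypentanoate | C/C(=C\CCCl)C/C=C/[C@@]1(C)CC[C@H]([C@@](C)(O)CCC(=O)OC)O1
F3 | step 8 | {[(3E)-6-chloro-3-methylhex-3-en-1-yl]sulfonyl}benzene | C/C(=C\CCCl)CCS(=O)(=O)c1ccccc1
F4 | step 8 | (4E)-2-(benzenesulfonyl)-7-chloro-4-methyl-1-[(2R,5R)-2-methyl-5-[(4S)-2,2,4-trimethyl-1,3-dioxolan-4-yl]oxolan-2-yl]hept-4-en-1-yl acetate (diastereomer mixture) | C/C(=C\CCCl)CC(C(OC(C)=O)[C@@]1(C)CC[C@H]([C@]2(C)COC(C)(C)O2)O1)S(=O)(=O)c1ccccc1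
F5 | step 16 | [(3E,6E)-4-methyl-7-[(2R,5R)-2-methyl-5-[(2S)-2-methyl-5-oxooxolan-2-yl]oxolan-2-yl]hepta-3,6-dien-1-yl]zinc iodide | C/C(=C\CC[Zn]I)C/C=C/[C@@]1(C)CC[C@H]([C@]2(C)CCC(=O)O2)O1
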